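The core is numbered C1 and C5 (bridgeheads), C2 (enone C=O), C3=C4 (styryl on C4), C6 (exo 3,5-dihydroxyphenyl), C7 (endo 4-hydroxyphenyl) and C8 (bridging C=O).
Enabling feature: bridgehead C1 is both the α-carbon of the C2 carbonyl group and the neighbour of benzylic C7 in the five-membered ring C1–C8–C5–C6–C7, the pattern left by a 1,2-shift of C7 from an oxygen-bearing C2 to C1.
Retrosynthesis: the four aryl O–CH3 bonds and the C8 ketal go first. Then C1–C7 is cut and C7 is re-bonded to C2, giving a 1-methoxybicyclo[2.2.2]octenyl sulfonate. Last come the styryl C=C (olefination) and the ring bonds C2–C7 and C5–C6 (Diels–Alder).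
Forward: the six-membered ring C1–C2–C3–C4–C5–C8 is the dearomatised ring of syringaldehyde. The cycloaddition lays the C6–C7 bridge across it, and the shift turns bicyclo[2.2.2] into bicyclo[3.2.1] by closing the five-membered ring.
Stereochemistry: the E geometry of the stilbene and the orientation of the cycloaddition fix C5, C6 and C7. A thermodynamically controlled reduction puts the leaving group syn to the etheno bridge, the shift inverts C1, and the absolute configuration comes from separating diastereomeric (1S)-camphorsulfonates, the sulfonate also being the leaving group.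

Key step: step 6

Remark: 4, 6 and 7 are racemates drawn as the enantiomer that is carried on; the bicyclo[2.2.2] compounds are numbered C1 (bridgehead OMe), C2 (C=O or carbinol), C3 (ketal), C4 (bridgehead H), C5=C6 (etheno bridge), C7 (4-methoxyphenyl), C8 (3,5-dimethoxyphenyl), and these atoms become C2, C1, C8, C5, C4, C3, C7 and C6 of the bicyclo[3.2.1] core.

Step 1
Reactants: 1 syringaldehyde (4-hydroxy-3,5-dimethoxybenzaldehyde)
Product: 2 3,3,5-trimethoxy-4-oxocyclohexa-1,5-diene-1-carbaldehyde (masked o-benzoquinone)
Conditions: PhI(OAc)2 (1.1 equiv), MeOH, 0 °C; solvent removed, used crude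
Reagents that add atoms: methanol, CO
Why: Oxidative dearomatisation of a 2,6-dimethoxyphenol with a trivalent iodine reagent in methanol places the incoming methoxy group on an ortho carbon that already bears one (masked o-benzoquinone formation), the para formyl group cannot divert the oxidation into a quinone methide as a styryl arm could, the remaining ortho methoxy group slows self-dimerisation, and no stereocentre is formed.

Step 2
Reactants: 2 3,3,5-trimethoxy-4-oxocyclohexa-1,5-diene-1-carbaldehyde; 3 (E)-3,4',5-trimethoxystilbene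
Product: 4 rac-(1R*,4S*,7R*,8S*)-8-(3,5-dimethoxyphenyl)-1,3,3-trimethoxy-7-(4-methoxyphenyl)-2-oxobicyclo[2.2.2]oct-5-ene-5-carbaldehyde (7-aryl syn to the etheno bridge; 8-aryl syn to the ketal bridge)
Conditions: 3 (2 equiv), toluene, 120 °C, sealed tube
Reagents that add atoms: none
Why: Inverse-electron-demand Diels–Alder reaction of a masked o-benzoquinone with a styrene-type alkene, in which the stilbene carbon β to the anisyl ring (the nucleophilic end) bonds to the dienone δ-carbon that is also β to the formyl group, the anisyl-bearing carbon closes onto the methoxy-bearing α-carbon, the anisyl ring takes the endo position under the diene as the aryl groups of styrenes do, the E geometry then puts the dimethoxyphenyl ring exo beside the ketal, and the enantiotopic faces of 2 give the four new stereocentres C1, C4, C7 and C8 in one relative configuration as a racemate.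

Step 3
Reactants: 4 the aldehyde adduct; 5 diethyl (4-methoxybenzyl)phosphonate
Product: 6 rac-(1R*,4S*,7R*,8S*)-8-(3,5-dimethoxyphenyl)-1,3,3-trimethoxy-7-(4-methoxyphenyl)-5-[(E)-2-(4-methoxyphenyl)ethenyl]bicyclo[2.2.2]oct-5-en-2-one
Conditions: 5 (1.2 equiv), KOtBu (1.2 equiv), THF, −78 °C to 0 °C
Reagents that add atoms: none
Why: The Horner–Wadsworth–Emmons olefination with a benzylic phosphonate is E-selective and picks the aldehyde because the ketone is flanked by two fully substituted carbons, neither carbonyl group can enolise, and no stereocentre is touched.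

Step 4
Reactants: 6 the styryl ketone
Product: 7 rac-(1R*,2S*,4S*,7R*,8S*)-8-(3,5-dimethoxyphenyl)-1,3,3-trimethoxy-7-(4-methoxyphenyl)-5-[(E)-2-(4-methoxyphenyl)ethenyl]bicyclo[2.2.2]oct-5-en-2-ol (hydroxyl syn to the etheno bridge)
Conditions: Al(OiPr)3 (0.5 equiv), iPrOH–toluene 1:1, acetone (0.2 equiv), 110 °C, sealed tube
Reagents that add atoms: none
Why: This is a Meerwein–Ponndorf–Verley reduction kept reversible by acetone (Oppenauer back-reaction), as used to equilibrate doubly neopentylic bicyclic carbinols: an irreversible hydride would enter from the open etheno face and leave the oxygen on the crowded diaryl side, whereas reversible hydride transfer lets the bulky aluminium alkoxide settle in the empty sector beside the sp2 bridge, which sets C2 with its oxygen syn to C5=C6.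

Step 5
Reactants: 7 the syn alcohol; 8 (1S)-(+)-camphor-10-sulfonyl chloride
Product: 9 (1R,2S,4S,7R,8S)-8-(3,5-dimethoxyphenyl)-1,3,3-trimethoxy-7-(4-methoxyphenyl)-5-[(E)-2-(4-methoxyphenyl)ethenyl]bicyclo[2.2.2]oct-5-en-2-yl (1S,4R)-camphor-10-sulfonate
Conditions: 8 (1.5 equiv), Et3N (3 equiv), DMAP (0.1 equiv), CH2Cl2, 0 °C to rt; diastereomers separated on silica gel or by crystallisation
Reagents that add atoms: none
Why: O-Sulfonylation of the secondary alcohol installs the nucleofuge and a resolving handle in one operation, since the two enantiomers of 7 give separable diastereomeric sulfonates, no bond to a stereocentre is broken, and the known camphor centres allow the absolute configuration of 9 to be read from a crystal structure.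

Step 6
Reactants: 9 the camphorsulfonate
Product: 11 (1R,5S,6S,7S)-6-(3,5-dimethoxyphenyl)-8,8-dimethoxy-7-(4-methoxyphenyl)-4-[(E)-2-(4-methoxyphenyl)ethenyl]bicyclo[3.2.1]oct-3-en-2-one, via methoxycarbenium ion 10 (not isolated)
Conditions: 2,6-lutidine (2 equiv), (CF3)2CHOH–H2O 9:1, 60 °C
Reagents that add atoms: water, O
Why: This is a semipinacol (Wagner–Meerwein type) rearrangement of a 2-sulfonyloxy bridgehead ether: as the sulfonate leaves C2 in the ionising solvent, the C1–C7 σ bond, which is antiperiplanar to the C2–O bond, swings over to C2, the charge lands on C1 as the methoxy-stabilised cation 10, and water turns 10 into the enone with loss of methanol. The closest known reactions are the solvolytic rearrangements of 1-methoxybicyclo[2.2.2]oct-5-en-2-yl sulfonates to bicyclo[3.2.1]octenones and the sulfonate-triggered bicyclo[2.2.2]-to-bicyclo[3.2.1] shifts of masked o-benzoquinone adducts that carry the same neighbouring ketal. The five-membered ring C1–C8–C5–C6–C7 (product numbering) closes by this intramolecular 1,2-alkyl shift, that is, by contraction of a six-membered ring of the bicyclo[2.2.2] frame, and not by a new intermolecular bond. The one new stereocentre, C1 of 11, forms with inversion because C7 arrives opposite the departing sulfonate, C7 migrates with retention, and C5 and C6 are bystanders. The step needs alkyl over vinyl migration and no shift from the ketal side: the syn sulfonate has only C1–C7 antiperiplanar (the vinyl carbon C6 is gauche and the π bond lies on the side of the leaving group), the anisyl group on C7 carries part of the charge in the bridged transition state, and the eclipsed C2–C3 bond leaves no ketal substituent aligned to move. Lutidine keeps the medium neutral, so the ketal and the new dienone should survive.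

Step 7
Reactants: 11 the ketal enone
Product: 12 (1R,5S,6S,7S)-6-(3,5-dimethoxyphenyl)-7-(4-methoxyphenyl)-4-[(E)-2-(4-methoxyphenyl)ethenyl]bicyclo[3.2.1]oct-3-ene-2,8-dione
Conditions: CF3CO2H–H2O 9:1, CH2Cl2, 0 °C to rt
Reagents that add atoms: water, O
Why: In this acid-catalysed ketal hydrolysis the bridging ketal is the only acid-labile group left, the aryl-conjugated dienone is electron-poor enough to tolerate the acid, and no stereocentre can epimerise because C1 and C5 are bridgeheads while C6 and C7 are not α to a carbonyl group.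

Step 8
Reactants: 12 the tetramethyl ether
Product: 13 (1R,5S,6S,7S)-6-(3,5-dihydroxyphenyl)-7-(4-hydroxyphenyl)-4-[(E)-2-(4-hydroxyphenyl)ethenyl]bicyclo[3.2.1]oct-3-ene-2,8-dione (CNP0288448.1)
Conditions: BBr3 (10 equiv), CH2Cl2, −78 °C to 0 °C; aq. NaHCO3
Reagents that add atoms: none
Why: Lewis-acid cleavage of aryl methyl ethers with BBr3, the usual last step for permethylated stilbenoid oligomers, removes all four methyl groups by bromide attack at methyl without touching C–C bonds or stereocentres, and the low temperature and buffered quench guard C7 against ionisation towards a quinone methide.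

Compound list
1 | syringaldehyde | COc1cc(C=O)cc(OC)c1O | starting material
2 | 3,3,5-trimethoxy-4-oxocyclohexa-1,5-diene-1-carbaldehyde | O=CC1=CC(OC)(OC)C(=O)C(OC)=C1 | intermediate
3 | (E)-3,4',5-trimethoxystilbene | COc1ccc(/C=C/c2cc(OC)cc(OC)c2)cc1 | starting material
4 | Diels–Alder adduct, 2-oxobicyclo[2.2.2]oct-5-ene-5-carbaldehyde (racemic; enantiomer shown is carried on) | CO[C@@]12C=C(C=O)[C@@H](C(OC)(OC)C1=O)[C@@H](c1cc(OC)cc(OC)c1)[C@@H]2c1ccc(OC)cc1 | intermediate
5 | diethyl (4-methoxybenzyl)phosphonate | CCOP(=O)(Cc1ccc(OC)cc1)OCC | starting material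
6 | 5-styryl bicyclo[2.2.2]oct-5-en-2-one (racemic; enantiomer shown is carried on) | CO[C@@]12C=C(/C=C/c3ccc(OC)cc3)[C@@H](C(OC)(OC)C1=O)[C@@H](c1cc(OC)cc(OC)c1)[C@@H]2c1ccc(OC)cc1 | intermediate
7 | bicyclo[2.2.2]oct-5-en-2-ol, OH syn to the etheno bridge (racemic; enantiomer shown is carried on) | CO[C@@]12C=C(/C=C/c3ccc(OC)cc3)[C@@H](C(OC)(OC)[C@H]1O)[C@@H](c1cc(OC)cc(OC)c1)[C@@H]2c1ccc(OC)cc1 | intermediate
8 | (1S)-(+)-camphor-10-sulfonyl chloride | CC1(C)[C@@H]2CC[C@@]1(CS(=O)(=O)Cl)C(=O)C2 | starting material
9 | (1R,2S,4S,7R,8S)-bicyclo[2.2.2]oct-5-en-2-yl (1S,4R)-camphor-10-sulfonate (key-step precursor) | CO[C@@]12C=C(/C=C/c3ccc(OC)cc3)[C@@H](C(OC)(OC)[C@H]1OS(=O)(=O)C[C@]34CC[C@H](CC3=O)C4(C)C)[C@@H](c1cc(OC)cc(OC)c1)[C@@H]2c1ccc(OC)cc1 | intermediate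
10 | methoxycarbenium ion (11 methylated on the C2 oxygen; camphorsulfonate counter-ion) | C[O+]=C1C=C(/C=C/c2ccc(OC)cc2)[C@H]2C(OC)(OC)[C@@H]1[C@@H](c1ccc(OC)cc1)[C@@H]2c1cc(OC)cc(OC)c1 | intermediate
11 | (1R,5S,6S,7S)-8,8-dimethoxybicyclo[3.2.1]oct-3-en-2-one (key-step product) | O=C1C=C(/C=C/c2ccc(OC)cc2)[C@H]2C(OC)(OC)[C@@H]1[C@@H](c1ccc(OC)cc1)[C@@H]2c1cc(OC)cc(OC)c1 | intermediate
12 | (1R,5S,6S,7S)-bicyclo[3.2.1]oct-3-ene-2,8-dione tetramethyl ether | O=C1C=C(/C=C/c2ccc(OC)cc2)[C@H]2C(=O)[C@@H]1[C@@H](c1ccc(OC)cc1)[C@@H]2c1cc(OC)cc(OC)c1 | intermediate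
13 | CNP0288448.1 | O=C1C=C(/C=C/c2ccc(O)cc2)[C@H]2C(=O)[C@@H]1[C@@H](c1ccc(O)cc1)[C@@H]2c1cc(O)cc(O)c1 | target

Total step count: 8. Longest linear sequence: 8 steps (1 to 13).

Steps most likely to fail

Step 2: the cycloaddition may be slow for a 1,2-diaryl alkene. The alkene may also turn round so that the dimethoxyphenyl ring goes endo to escape the ketal, which would invert C6 and C7 relative to the core. The fallback is a temporary tether; it sets out from 1 and 5 and comes back at 13. Commercial 3-hydroxy-5-methoxybenzaldehyde is alkylated with 3-bromopropan-1-ol (K2CO3, DMF) to 3-(3-hydroxypropoxy)-5-methoxybenzaldehyde F1, and olefination with 5 (KOtBu, 2.2 equiv) gives the stilbene alcohol F2. Oxidation of 1 with PhI(OAc)2 in CH2Cl2 in the presence of F2 in place of methanol gives the mixed-ketal masked o-benzoquinone F3. In F3 a three-carbon chain ties the ketal oxygen to the very ring that must end up beside the ketal. Heating in dilute toluene then allows only the wanted regiochemistry and orientation and gives the strapped adduct F4. The operations of steps 3 to 7 follow on the strapped series: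
- olefination to the strapped ketone F5
- equilibrating reduction to the strapped syn alcohol F6
- camphorsulfonylation and separation to the strapped sulfonate F7
- solvolytic shift to the strapped enone F8
- acid hydrolysis, which opens the strap at the ketal, to the hydroxypropyl ether F9

BBr3 cleaves the three methyl ethers and the hydroxypropyl ether of F9 alike and gives 13.

Step 4: hydride transfer to the hindered face may be too slow for the carbinols to equilibrate. Kinetic delivery from the etheno face would then prevail and the oxygen would end up anti to C5=C6, from where it would send the vinyl carbon instead of C7. The fallback makes C2 epimerisable by raising its neighbour to the ketone level; it sets out from 6 and comes back at 12. NaBH4 (MeOH–THF) gives the anti alcohol F10. Wet acetone with pyridinium tosylate removes the ketal, helped by relief of the contact with the 8-aryl group, and gives the anti α-hydroxy ketone F11. C2–H is now α to a carbonyl group, so Et3N or catalytic DBU equilibrates it through the enediolate to the syn α-hydroxy ketone F12, with the hydroxyl in the free sector beside the etheno bridge. Sulfonylation with 8 and separation as in step 5 give the keto sulfonate F13, and solvolysis as in step 6 delivers 12 directly, so step 7 is saved.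

Step 6: the inductive pull of the ketal next to C2 may hold back ionisation, so that prolonged heating brings solvent attack at sulfur or loss of the ketal before the shift. The fallback uses a far better nucleofuge, made and consumed in situ, with the resolution moved one step back; it sets out from 7 and comes back at 11. The enantiomers of 7 are separated by preparative chromatography on a chiral stationary phase. The (1R,2S,4S,7R,8S) enantiomer is treated with Tf2O and 2,6-di-tert-butyl-4-methylpyridine in CH2Cl2 at −78 °C to give the triflate F14, which ionises to 10 on warming, and an aqueous NaHCO3 quench gives 11.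

Further compounds
F1 | step 2 | 3-(3-hydroxypropoxy)-5-methoxybenzaldehyde | O=Cc1cc(OC)cc(OCCCO)c1
F2 | step 2 | 3-{3-methoxy-5-[(E)-2-(4-methoxyphenyl)ethenyl]phenoxy}propan-1-ol | OCCCOc1cc(OC)cc(/C=C/c2ccc(OC)cc2)c1
F3 | step 2 | mixed-ketal masked o-benzoquinone (racemic at the ketal carbon) | O=CC1=CC(OC)(OCCCOc2cc(OC)cc(/C=C/c3ccc(OC)cc3)c2)C(=O)C(OC)=C1
F4 | step 2 | strapped Diels–Alder adduct, aldehyde (racemic; enantiomer shown) | CO[C@@]12C=C(C=O)[C@@H]3[C@@H](c4cc(OC)cc(OCCCO[C@]3(OC)C1=O)c4)[C@@H]2c1ccc(OC)cc1
F5 | step 2 | strapped styryl ketone (racemic; enantiomer shown) | CO[C@@]12C=C(/C=C/c5ccc(OC)cc5)[C@@H]3[C@@H](c4cc(OC)cc(OCCCO[C@]3(OC)C1=O)c4)[C@@H]2c1ccc(OC)cc1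
F6 | step 2 | strapped syn alcohol (racemic; enantiomer shown) | CO[C@@]12C=C(/C=C/c5ccc(OC)cc5)[C@@H]3[C@@H](c4cc(OC)cc(OCCCO[C@]3(OC)[C@H]1O)c4)[C@@H]2c1ccc(OC)cc1
F7 | step 2 | strapped (1S,4R)-camphor-10-sulfonate, single diastereomer | CO[C@@]12C=C(/C=C/c5ccc(OC)cc5)[C@@H]3[C@@H](c4cc(OC)cc(OCCCO[C@]3(OC)[C@H]1OS(=O)(=O)C[C@]67CC[C@H](CC6=O)C7(C)C)c4)[C@@H]2c1ccc(OC)cc1
F8 | step 2 | strapped bicyclo[3.2.1]oct-3-en-2-one (mixed ketal at C8) | O=C1C=C(/C=C/c3ccc(OC)cc3)[C@H]2[C@]4(OC)OCCCOc3cc(OC)cc(c3)[C@H]2[C@H](c2ccc(OC)cc2)[C@H]14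
F9 | step 2 | 2,8-dione with a 3-hydroxypropyl ether in place of one methyl ether | O=C1C=C(/C=C/c2ccc(OC)cc2)[C@H]2C(=O)[C@@H]1[C@@H](c1ccc(OC)cc1)[C@@H]2c1cc(OC)cc(OCCCO)c1
F10 | step 4 | anti alcohol, C2 epimer of 7 (racemic; enantiomer shown) | CO[C@@]12C=C(/C=C/c3ccc(OC)cc3)[C@@H](C(OC)(OC)[C@@H]1O)[C@@H](c1cc(OC)cc(OC)c1)[C@@H]2c1ccc(OC)cc1
F11 | step 4 | anti α-hydroxy ketone (racemic; enantiomer shown) | CO[C@@]12C=C(/C=C/c3ccc(OC)cc3)[C@@H](C(=O)[C@@H]1O)[C@@H](c1cc(OC)cc(OC)c1)[C@@H]2c1ccc(OC)cc1
F12 | step 4 | syn α-hydroxy ketone (racemic; enantiomer shown) | CO[C@@]12C=C(/C=C/c3ccc(OC)cc3)[C@@H](C(=O)[C@H]1O)[C@@H](c1cc(OC)cc(OC)c1)[C@@H]2c1ccc(OC)cc1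
F13 | step 4 | syn keto (1S,4R)-camphor-10-sulfonate, single diastereomer | CO[C@@]12C=C(/C=C/c3ccc(OC)cc3)[C@@H](C(=O)[C@H]1OS(=O)(=O)C[C@]34CC[C@H](CC3=O)C4(C)C)[C@@H](c1cc(OC)cc(OC)c1)[C@@H]2c1ccc(OC)cc1
F14 | step 6 | (1R,2S,4S,7R,8S)-triflate of 7 | CO[C@@]12C=C(/C=C/c3ccc(OC)cc3)[C@@H](C(OC)(OC)[C@H]1OS(=O)(=O)C(F)(F)F)[C@@H](c1cc(OC)cc(OC)c1)[C@@H]2c1ccc(OC)cc1
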